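The numbers in the tables were generated by integration for an exercise, noise included.

You have 3 questions about this flask, and the first two can be read almost directly from the earlier runs.

| flask | starting material | second substrate | enzyme | remark | time |
|---|---|---|---|---|---|
| Friday's | 0.050 M | 1 equiv (fed, over 8.0 min) | 0.014 mol% | run made earlier; the fed solution adds 0.20 times the starting volume |  |
| Thursday's | 0.050 M | 1 equiv (fed, over 8.0 min) | 0.032 mol% | run made earlier; the fed solution adds 0.20 times the starting volume |  |
| flask | 0.050 M | 1.00 equiv (fed, over 8.0 min) | 0.021 mol% | the fed solution adds 0.20 times the starting volume | 6.0 h |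

| run | time / h | starting material / % | target / % |
|---|---|---|---|
| Friday's | 0.500 | 20 | 17 |
| Friday's | 1.33 | 5 | 28 |
| Friday's | 2.50 | 3 | 31 |
| Friday's | 4.00 | 0 | 31 |
| Friday's | 6.00 | 0 | 32 |
| Friday's | 8.00 | 0 | 31 |
| Thursday's | 0.500 | 17 | 27 |
| Thursday's | 1.33 | 5 | 40 |
| Thursday's | 2.50 | 0 | 42 |
| Thursday's | 4.00 | 0 | 42 |
| Thursday's | 6.00 | 0 | 41 |
| Thursday's | 8.00 | 0 | 41 |

(standard deviation of a reading: 1.5 percentage points)

- which holds at 6.0 h: what has brought the reaction to rest, or that it has not come to rest (it is still moving / forward and back rates have come level / no working catalyst is left / all of the starting material has reacted)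
- how much of the starting material has reacted by 6.0 h
- how much target there is at 6.0 h, in percent of the starting material charged

- charges are per starting volume, the dose included; the dosed solution carries all of it
- the reaction counts as stopped when no species that holds the starting material changes by six tenths of a point or more over the second half of the time

Both runs read 0% starting material from 4.00 h on, and the flask's loading lies between theirs. So I expect it to be fully converted and at rest by 6.0 h.

The amount of target needs a number. Take the mean target over the last four readings of each run and form the odds, target over the remainder:

Friday: 31.2%, odds 0.455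

Thursday: 41.5%, odds 0.709

The odds rise 1.56-fold for a loading up 2.29-fold, close to its square root, 1.51. So divide the odds by the root of the loading, taken as a fraction:

Friday 38.4, Thursday 39.7, mean 39.0

This mean is the odds number, a kind of selectivity factor: the target's odds per root of loading. The root was picked from these same two runs, so their ratio, 1.03, is no test of it, and both ran at 0.050 M, so concentration is untested. For the flask:

odds = 0.566, target = 36.1%

The forecast gives all of the starting material has reacted, 100% reacted and 36% target, holding that “The yield is set by enzyme competing with an enzyme-independent loss channel”.

The flask gives all of the starting material has reacted, >99.9% reacted and 37.0% target.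

    starting material + enzyme ⇌ complex A (K = 21.0 L mol⁻¹, k = 3.80 × 10⁵ L mol⁻¹ min⁻¹)
    complex A → enzyme + target (k = 250 min⁻¹)
    second substrate + enzyme ⇌ complex B (K = 18.0 L mol⁻¹, k = 5.20 × 10⁵ L mol⁻¹ min⁻¹)
    complex B → enzyme + second product (k = 31000 min⁻¹)
    2 complex A ⇌ resting dimer (K = 1.80 × 10⁷ L mol⁻¹, k = 35000 L mol⁻¹ min⁻¹)
    2 starting material → homo dimer (k = 1.00 L mol⁻¹ min⁻¹)

The flask's odds number is 40.5, against 39.0 from the runs. A second flask at 0.013 M, same equivalents and loading, gives 51.9% target with 0.74% starting material still unbound, and the number 74.4, up 1.84-fold for a dilution whose root is 1.96. The asked flask has come to rest, with 0% starting material left and a largest change of 0.5 percentage points in the share of any substrate, intermediate or product over the second half. Ten times the time leaves the asked flask's target at 37.0%, while its resting dimer falls from 32.7% to 0.0600% of the catalyst charged.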